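**Plan**

1. Retrosynthesis: remove the three benzyl groups, cut the aryl–C(=O)Pr bond (Friedel–Crafts), then cut two bonds of the dimethylated ring at once: ring C=O carbon to the benzyl-bearing ring carbon, and acetyl-bearing ring carbon to the enol carbon next to CMe2. This leaves diketene and an acyclic β-keto ester, which is cut at aryl–CH2 into 1,3,5-tris(benzyloxy)benzene and a vinyl ketone made from methyl 2,2-dimethylacetoacetate and formaldehyde.
2. Enabling feature: the six carbons of the dimethylated ring alternate C=O and substituted carbon (a head-to-tail array of three ketene units), and the CMe2 carbon has no hydrogen. The four-carbon piece ArCH2CH2–CO–CMe2–CO2Me therefore enolises at one carbon only and its ester cannot enolise, so it is a 1,4 C-nucleophile/C-electrophile that matches the electrophilic carbonyl and nucleophilic α-carbon of diketene.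
3. Forward: the chain aryl–CH2CH2–CO–CMe2–CO2Me is joined first; the acetylated dimethylcyclohexanetrione ring then arises in one pot by acetoacetylation and Dieckmann closure. The aromatic ring is preformed, butyrylated afterwards (a butyryl ketone would compete in the enolisation) and deprotected last.
4. Benzyl ethers keep the phenols silent in the base step and block quinone-methide scrambling of the CH2 bridge.
5. Stereochemistry: the target has no stereocentre and no stereogenic double bond, so nothing has to be set.

Key step: step 3

Assumption: the enolised tri- and tetracarbonyl arrays are drawn as one tautomer each, and stabilised diketene and 1,3,5-tris(benzyloxy)benzene are taken as purchasable.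

**Route**

Step 1
Reactants: 1 methyl 2,2-dimethyl-3-oxobutanoate; 2 formaldehyde (as paraformaldehyde)
Product: 3 methyl 2,2-dimethyl-3-oxopent-4-enoate
Conditions: (CH2O)n, i-Pr2NH·CF3CO2H (1 equiv), CF3CO2H (cat.), THF, reflux
Reagents that add atoms: formaldehyde 2 (as paraformaldehyde), C=O
Why: Mannich-type α-methylenation, in which the iminium ion from the ammonium salt and formaldehyde is taken up by the enol of the methyl ketone and loss of the amine gives the vinyl ketone; only the CH3 group can enolise because the other α-carbon is quaternary.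

Step 2
Reactants: 3 methyl 2,2-dimethyl-3-oxopent-4-enoate; 4 1,3,5-tris(benzyloxy)benzene
Product: 5 methyl 2,2-dimethyl-3-oxo-5-[2,4,6-tris(benzyloxy)phenyl]pentanoate
Conditions: Sc(OTf)3 (5 mol %), MeCN, rt; 4 in excess (3 equiv)
Reagents that add atoms: none
Why: Friedel–Crafts-type conjugate addition (hydroarylation) of the strongly π-nucleophilic trialkoxyarene to the vinyl ketone, which Sc(OTf)3 should activate by chelation between ketone and ester carbonyls; the three ring CH positions of 4 are equivalent and the excess of 4 suppresses a second alkylation.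

Step 3
Reactants: 5 methyl 2,2-dimethyl-3-oxo-5-[2,4,6-tris(benzyloxy)phenyl]pentanoate; 6 diketene
Product: 9 2-acetyl-3,5-dihydroxy-4,4-dimethyl-6-[2,4,6-tris(benzyloxy)benzyl]cyclohexa-2,5-dien-1-one, via lithium enolate 7 (not isolated), via open-chain triketo ester 8 (not isolated)
Conditions: LiN(SiMe3)2 (1.05 equiv), THF, −78 °C; diketene, −78 to 0 °C; then KOt-Bu (1.5 equiv), 0 to 50 °C; aq. HCl
Reagents that add atoms: diketene 6, C=C1CC(=O)O1
Why: Proposed new method: the ketone of 5 can enolise only toward its CH2 (the other α-carbon is CMe2 and the ester has no α-hydrogen), so LiN(SiMe3)2 should give the single enolate 7, whose carbon opens diketene at the lactone carbonyl (acyl–oxygen cleavage) to the triketo ester 8 as its enolate; KOt-Bu then forms the dianion, and the carbon between the new ketone and the acetyl carbonyl attacks the methyl ester on CMe2 (Dieckmann condensation), the acidic cyclic product capturing the methoxide set free. The closest known reaction types are the C-acetoacetylation of stabilised carbanions by diketene, the base-induced Claisen cyclisation of 3,5,7-triketo esters to acylphloroglucinols and Dieckmann closures onto esters bound to a quaternary carbon. The six-membered ring closes 6-exo-trig at the ester carbonyl through the enolate carbon. No stereocentre arises. The step needs C- over O-acylation of 7 and closure through carbon, not oxygen: lithium chelation in the forming β-diketonate should favour C-acylation, fast internal proton transfer in 8 should stop the liberated enolate from reacting with more diketene, and the alkoxide returns enol esters or an enol lactone to the open chain so that the most stabilised anion, that of the carbocycle, collects the material. Aldol closures are excluded because CMe2 cannot enolise, and the dianion keeps the ketone beside CMe2 safe from retro-Claisen attack.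

Step 4
Reactants: 9 2-acetyl-3,5-dihydroxy-4,4-dimethyl-6-[2,4,6-tris(benzyloxy)benzyl]cyclohexa-2,5-dien-1-one; 10 butanoic acid
Product: 11 2-acetyl-6-[2,4,6-tris(benzyloxy)-3-butanoylbenzyl]-3,5-dihydroxy-4,4-dimethylcyclohexa-2,5-dien-1-one
Conditions: PrCO2H, (CF3CO)2O, CH2Cl2, 0 °C to rt; then MeOH/H2O
Reagents that add atoms: butanoic acid 10, CCCC(=O)O
Why: Friedel–Crafts acylation by the mixed butanoic trifluoroacetic anhydride formed in the flask, without a metal Lewis acid that would cleave benzyl ethers; the two free positions of the trialkoxyarene are equivalent, the first acyl group deactivates the ring against a second, and enol esters formed on the triketone are hydrolysed in the aqueous methanol quench.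

Step 5
Reactants: 11 2-acetyl-6-[2,4,6-tris(benzyloxy)-3-butanoylbenzyl]-3,5-dihydroxy-4,4-dimethylcyclohexa-2,5-dien-1-one
Product: 12 2-acetyl-6-(3-butanoyl-2,4,6-trihydroxybenzyl)-3,5-dihydroxy-4,4-dimethylcyclohexa-2,5-dien-1-one (CNP0284663.0)
Conditions: H2 (1 atm), Pd/C, EtOAc, rt
Reagents that add atoms: none
Why: Catalytic hydrogenolysis of the three benzyl aryl ethers; the hydrogen-bonded aryl ketone and the enolised β-triketone should not be reduced under these mild conditions.

**Compound list**

1 | methyl 2,2-dimethyl-3-oxobutanoate | CC(=O)C(C)(C)C(=O)OC | starting material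
2 | formaldehyde (used as paraformaldehyde) | C=O | starting material
3 | methyl 2,2-dimethyl-3-oxopent-4-enoate | C=CC(=O)C(C)(C)C(=O)OC | intermediate
4 | 1,3,5-tris(benzyloxy)benzene | c1ccc(COc2cc(OCc3ccccc3)cc(OCc3ccccc3)c2)cc1 | starting material
5 | methyl 2,2-dimethyl-3-oxo-5-[2,4,6-tris(benzyloxy)phenyl]pentanoate | COC(=O)C(C)(C)C(=O)CCc1c(OCc2ccccc2)cc(OCc2ccccc2)cc1OCc1ccccc1 | intermediate
6 | diketene (4-methylideneoxetan-2-one) | C=C1CC(=O)O1 | starting material
7 | lithium enolate: lithium (Z)-enolate of 5 at the ketone CH2 | COC(=O)C(C)(C)/C(O[Li])=C/Cc1c(OCc2ccccc2)cc(OCc2ccccc2)cc1OCc1ccccc1 | intermediate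
8 | open-chain triketo ester: methyl 2,2-dimethyl-3,5,7-trioxo-4-[2,4,6-tris(benzyloxy)benzyl]octanoate (present as its enolate salt, drawn neutral) | COC(=O)C(C)(C)C(=O)C(Cc1c(OCc2ccccc2)cc(OCc2ccccc2)cc1OCc1ccccc1)C(=O)CC(C)=O | intermediate
9 | 2-acetyl-3,5-dihydroxy-4,4-dimethyl-6-[2,4,6-tris(benzyloxy)benzyl]cyclohexa-2,5-dien-1-one | CC(=O)C1=C(O)C(C)(C)C(O)=C(Cc2c(OCc3ccccc3)cc(OCc3ccccc3)cc2OCc2ccccc2)C1=O | intermediate
10 | butanoic acid | CCCC(=O)O | starting material
11 | 2-acetyl-6-[2,4,6-tris(benzyloxy)-3-butanoylbenzyl]-3,5-dihydroxy-4,4-dimethylcyclohexa-2,5-dien-1-one | CCCC(=O)c1c(OCc2ccccc2)cc(OCc2ccccc2)c(CC2=C(O)C(C)(C)C(O)=C(C(C)=O)C2=O)c1OCc1ccccc1 | intermediate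
12 | 2-acetyl-6-(3-butanoyl-2,4,6-trihydroxybenzyl)-3,5-dihydroxy-4,4-dimethylcyclohexa-2,5-dien-1-one (CNP0284663.0) | CCCC(=O)c1c(O)cc(O)c(CC2=C(O)C(C)(C)C(O)=C(C(C)=O)C2=O)c1O | target

**Count and risks**

Total step count: 5. Longest linear sequence: 5 steps (1 → 3 → 5 → 9 → 11 → 12).

Steps most likely to fail:

Step 3 (proposed new method). What may go wrong: acylation of enolate 7 at oxygen, enolate-triggered oligomerisation of diketene, or ring closure through the enolate oxygen and retro-Claisen cleavage beside CMe2 in place of the Dieckmann closure. Fallback with known chemistry, setting out from 4 (and formaldehyde 2) and coming back at 9: the dimethylated ring is made by dearomatisation instead of annulation. Purchased 2,4,6-trihydroxyacetophenone is C,C-dimethylated (MeI, NaOMe, MeOH) to 2-acetylfilicinic acid F1. F1 is condensed with formaldehyde 2 (Knoevenagel) to the 6-methylene trione F2, which is not isolated. Arene 4, used in excess with Sc(OTf)3 or AcOH as catalyst, should add to F2 in a Friedel–Crafts-type Michael addition and give 9.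

Step 4. What may go wrong: acid-promoted ionisation of the trialkoxybenzyl–carbon bond with loss or scrambling of the CH2 bridge, competing O-acylation of the enols, or loss of benzyl groups in the acidic acylating medium. Fallback, setting out from 9 and coming back at 12: the order is reversed and a nitrile is used as the acyl source. Hydrogenolysis of 9 (H2, Pd/C, EtOAc) should give the triol F3. A Houben–Hoesch reaction of F3 with butyronitrile (ZnCl2, HCl, Et2O, 0 °C) should give the ketiminium chloride F4, and hydrolysis of F4 in warm water should give 12.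

Step 2. What may go wrong: double alkylation of the electron-rich arene and acid-induced polymerisation of the vinyl ketone. Fallback, setting out from 4 and 1 and coming back at 5: the aryl–CH2 carbon is brought in as an aldehyde. Vilsmeier–Haack formylation of 4 (POCl3, DMF; aqueous NaOAc) should give 2,4,6-tris(benzyloxy)benzaldehyde F5. Addition of the lithium enolate of 1 (LiN(i-Pr)2, THF, −78 °C) to F5 should give the racemic aldol F6, and acid-catalysed dehydration (p-TsOH cat., toluene) the (E)-enone F7. Conjugate reduction of F7 with [(Ph3P)CuH]6, which spares benzyl ethers and ketones, should give 5.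

**Further compounds**

F1 | step 3 | 2-acetylfilicinic acid (2-acetyl-3,5-dihydroxy-4,4-dimethylcyclohexa-2,5-dien-1-one) | CC(=O)C1=C(O)C(C)(C)C(O)=CC1=O
F2 | step 3 | 2-acetyl-3-hydroxy-4,4-dimethyl-6-methylidenecyclohex-2-ene-1,5-dione | CC(=O)C1=C(O)C(C)(C)C(=O)C(=C)C1=O
F3 | step 4 | 2-acetyl-3,5-dihydroxy-4,4-dimethyl-6-(2,4,6-trihydroxybenzyl)cyclohexa-2,5-dien-1-one | CC(=O)C1=C(O)C(C)(C)C(O)=C(Cc2c(O)cc(O)cc2O)C1=O
F4 | step 4 | ketiminium chloride of the target (butan-1-iminium at the aryl ketone carbon) | CCCC(=[NH2+])c1c(O)cc(O)c(CC2=C(O)C(C)(C)C(O)=C(C(C)=O)C2=O)c1O.[Cl-]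
F5 | step 2 | 2,4,6-tris(benzyloxy)benzaldehyde | O=Cc1c(OCc2ccccc2)cc(OCc2ccccc2)cc1OCc1ccccc1
F6 | step 2 | methyl 5-hydroxy-2,2-dimethyl-3-oxo-5-[2,4,6-tris(benzyloxy)phenyl]pentanoate (racemic) | COC(=O)C(C)(C)C(=O)CC(O)c1c(OCc2ccccc2)cc(OCc2ccccc2)cc1OCc1ccccc1
F7 | step 2 | methyl (E)-2,2-dimethyl-3-oxo-5-[2,4,6-tris(benzyloxy)phenyl]pent-4-enoate | COC(=O)C(C)(C)C(=O)/C=C/c1c(OCc2ccccc2)cc(OCc2ccccc2)cc1OCc1ccccc1
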